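Numbering: C1(aryl)–O2–C3–C3a(OH)–C4(aryl)–O5–C6–C6a; ring A holds O2, ring B holds O5. The route rests on cutting the aryl–C1 bond together with C3a–C6a: C6–C6a–C1 is then a propargyl group on O5 and the tertiary carbinol C3a a ketone. A rhodium-catalysed arylative cyclisation of this acyclic alkynyl ketone with an arylboronic acid forges the aryl–C1 bond, closes ring B and sets C3a under control of C4 in one operation. The precursor, an α-propargyloxy ketone made by asymmetric O–H insertion, carries a single stereocentre. A cobalt-hydride hydroalkoxylation of the resulting styrene then closes ring A and sets C6a and C1.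

Key step: step 7

Remark: the sense of induction in step 3 is set by the spiro bis(oxazoline) ligand; the ligand stereoisomer that delivers the (R)-ether is the one used.

Step 1
Reactants: 1 methyl 2-(4-hydroxy-3-methoxyphenyl)acetate
Product: 2 methyl 2-[4-(tert-butyldimethylsilyloxy)-3-methoxyphenyl]acetate
Conditions: TBSCl, imidazole, DMF, 0 °C to rt
Reagents that add atoms: tert-butyldimethylsilyl chloride, CC(C)(C)[Si](C)(C)Cl
Why: Imidazole-promoted silyl ether formation masks the phenol, which would otherwise consume base in the diazo transfer and compete in the O–H insertion; no stereocentre is formed.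

Step 2
Reactants: 2 methyl 2-[4-(tert-butyldimethylsilyloxy)-3-methoxyphenyl]acetate
Product: 3 methyl 2-[4-(tert-butyldimethylsilyloxy)-3-methoxyphenyl]-2-diazoacetate
Conditions: 4-acetamidobenzenesulfonyl azide, DBU, MeCN, 0 °C to rt
Reagents that add atoms: 4-acetamidobenzenesulfonyl azide, CC(=O)Nc1ccc(cc1)S(=O)(=O)N=[N+]=[N-]
Why: Regitz diazo transfer, in which DBU deprotonates the benzylic ester-activated CH2 and the enolate takes N2 from the sulfonyl azide; no stereocentre is formed.

Step 3
Reactants: 3 methyl 2-[4-(tert-butyldimethylsilyloxy)-3-methoxyphenyl]-2-diazoacetate; 4 prop-2-yn-1-ol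
Product: 5 methyl (2R)-2-[4-(tert-butyldimethylsilyloxy)-3-methoxyphenyl]-2-(prop-2-yn-1-yloxy)acetate
Conditions: Fe(ClO4)2·4H2O (5 mol %), 7,7′-bis(4-phenyl-4,5-dihydrooxazol-2-yl)-1,1′-spirobiindane (6 mol %, whichever stereoisomer leads to the 2R ether), NaB[3,5-(CF3)2C6H3]4 (6 mol %), 4 (2 equiv), CHCl3, 40 °C
Reagents that add atoms: none
Why: Enantioselective metal-carbene O–H insertion, in which the iron carbene from 3 is captured by the hydroxyl of 4 to an oxonium ylide whose proton shift inside the chiral ligand pocket sets C4 as (R), the O–H bond being expected to react far faster than the alkyne π bond, as allylic alcohols do in this reaction.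

Step 4
Reactants: 5 methyl (2R)-2-[4-(tert-butyldimethylsilyloxy)-3-methoxyphenyl]-2-(prop-2-yn-1-yloxy)acetate
Product: 6 (2R)-2-[4-(tert-butyldimethylsilyloxy)-3-methoxyphenyl]-N-methoxy-N-methyl-2-(prop-2-yn-1-yloxy)acetamide
Conditions: MeNH(OMe)·HCl, AlMe3, CH2Cl2, 0 °C to rt
Reagents that add atoms: N,O-dimethylhydroxylamine hydrochloride, CNOC.Cl
Why: Weinreb aminolysis of the ester by the aluminium amide formed in the flask, a Lewis-acidic and only weakly basic amide transfer that should leave the α-aryl-α-alkoxy stereocentre and the alkyne untouched.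

Step 5
Reactants: 6 (2R)-2-[4-(tert-butyldimethylsilyloxy)-3-methoxyphenyl]-N-methoxy-N-methyl-2-(prop-2-yn-1-yloxy)acetamide
Product: 7 (1R)-1-[4-(tert-butyldimethylsilyloxy)-3-methoxyphenyl]-3-(methoxymethoxy)-1-(prop-2-yn-1-yloxy)propan-2-one
Conditions: Bu3SnCH2OCH2OCH3 (2.5 equiv), n-BuLi (2.4 equiv), THF, −78 °C; then 6, −78 °C; NH4Cl quench at −78 °C
Reagents that add atoms: tributyl[(methoxymethoxy)methyl]stannane, CCCC[Sn](CCCC)(CCCC)COCOC
Why: Weinreb ketone synthesis with an α-alkoxymethyllithium from tin–lithium exchange, in which one equivalent of reagent is consumed by the alkyne C–H, the chelated tetrahedral adduct holds until the cold quench so that addition stops at the ketone, and the C4 configuration should be kept at −78 °C.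

Step 6
Reactants: 8 (4-hydroxy-3-methoxyphenyl)boronic acid
Product: 9 [4-(tert-butyldimethylsilyloxy)-3-methoxyphenyl]boronic acid
Conditions: TBSCl, imidazole, DMF, 0 °C to rt; aqueous work-up
Reagents that add atoms: tert-butyldimethylsilyl chloride, CC(C)(C)[Si](C)(C)Cl
Why: Silyl ether formation at the phenol gives an aryl donor whose oxygen is inert towards the oxidant of step 8; no stereocentre is formed.

Step 7
Reactants: 7 (1R)-1-[4-(tert-butyldimethylsilyloxy)-3-methoxyphenyl]-3-(methoxymethoxy)-1-(prop-2-yn-1-yloxy)propan-2-one; 9 [4-(tert-butyldimethylsilyloxy)-3-methoxyphenyl]boronic acid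
Product: 10 (2R,3S,4Z)-2-[4-(tert-butyldimethylsilyloxy)-3-methoxyphenyl]-4-{[4-(tert-butyldimethylsilyloxy)-3-methoxyphenyl]methylidene}-3-[(methoxymethoxy)methyl]tetrahydrofuran-3-ol
Conditions: [Rh(OH)(cod)]2 (3 mol %), 9 (2.5 equiv), 1,4-dioxane/H2O 20:1, rt
Reagents that add atoms: none
Why: Transmetalation of 9 to [Rh(OH)(cod)]2 gives an aryl–rhodium species (monovalent rhodium) that adds syn across the terminal alkyne with the aryl group on the unhindered terminal carbon C1 and rhodium on C6a, after which the alkenyl–rhodium adds to the neighbouring ketone C3a and water releases the tertiary alcohol and regenerates Rh–OH. The closest known reaction type is the rhodium-catalysed arylative cyclisation of alkynones and alkynals with arylboronic acids, which also runs on terminal propargyl ethers. Ring B (C3a–C4–O5–C6–C6a) closes in a 5-exo-trig mode by attack of C6a on the carbonyl carbon. The new stereocentre C3a is controlled by C4: in the four-centre C–Rh/C=O transition state the CH2OMOM arm of the ketone should lie trans to the C4 aryl group, so the hydroxyl ends up cis to it, while syn addition fixes the (Z) alkene. The step needs aryl transfer to C1, ring closure faster than β-alkoxide loss or protonation of the alkenyl–rhodium, and no erosion at C4; these are secured by the terminal alkyne, by the short tether to an electrophilic α,α′-dialkoxy ketone, and by room-temperature conditions in which the only base is catalytic Rh–OH.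

Step 8
Reactants: 10 (2R,3S,4Z)-2-[4-(tert-butyldimethylsilyloxy)-3-methoxyphenyl]-4-{[4-(tert-butyldimethylsilyloxy)-3-methoxyphenyl]methylidene}-3-[(methoxymethoxy)methyl]tetrahydrofuran-3-ol
Product: 11 (1S,3aS,4R,6aR)-1,4-bis[4-(tert-butyldimethylsilyloxy)-3-methoxyphenyl]tetrahydro-1H,3H-furo[3,4-c]furan-3a-ol
Conditions: [N,N′-bis(3,5-di-tert-butylsalicylidene)-1,2-cyclohexanediaminato]cobalt (C36H52CoN2O2, 5 mol %), N-fluoro-2,4,6-trimethylpyridinium triflate, (Me2SiH)2O, PhCF3, 0 °C to rt
Reagents that add atoms: none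
Why: Mukaiyama-type cobalt-hydride hydrogen-atom transfer with radical-polar crossover (deprotective hydroalkoxylation), in which H adds to C6a, the benzylic C1 radical is oxidised to the p-siloxybenzyl cation and the MOM ether oxygen O2 closes ring A with loss of the MOM cation; only the C6a epimer with C1 and C3 cis can form the cis-fused bicycle (the other should revert to the alkene by proton loss), which puts H-6a cis to the C3a hydroxyl, and the aryl group should take the convex face at C1 as in quinone-methide closures to furofurans.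

Step 9
Reactants: 11 (1S,3aS,4R,6aR)-1,4-bis[4-(tert-butyldimethylsilyloxy)-3-methoxyphenyl]tetrahydro-1H,3H-furo[3,4-c]furan-3a-ol
Product: 12 8-hydroxypinoresinol, (1S,3aS,4R,6aR)-1,4-bis(4-hydroxy-3-methoxyphenyl)tetrahydro-1H,3H-furo[3,4-c]furan-3a-ol
Conditions: Bu4NF, AcOH, THF, 0 °C
Reagents that add atoms: none
Why: Fluoride cleavage of the two aryl silyl ethers driven by Si–F bond formation, buffered with acetic acid so that the phenoxides cannot open the benzylic ethers through quinone methides; no stereocentre is touched.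

Compound list
1 | methyl 2-(4-hydroxy-3-methoxyphenyl)acetate (methyl homovanillate) | COC(=O)Cc1ccc(O)c(OC)c1 | starting material
2 | methyl 2-[4-(tert-butyldimethylsilyloxy)-3-methoxyphenyl]acetate | COC(=O)Cc1ccc(O[Si](C)(C)C(C)(C)C)c(OC)c1 | intermediate
3 | methyl 2-[4-(tert-butyldimethylsilyloxy)-3-methoxyphenyl]-2-diazoacetate | COC(=O)C(=[N+]=[N-])c1ccc(O[Si](C)(C)C(C)(C)C)c(OC)c1 | intermediate
4 | prop-2-yn-1-ol | C#CCO | starting material
5 | methyl (2R)-2-[4-(tert-butyldimethylsilyloxy)-3-methoxyphenyl]-2-(prop-2-yn-1-yloxy)acetate | COC(=O)[C@H](OCC#C)c1ccc(O[Si](C)(C)C(C)(C)C)c(OC)c1 | intermediate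
6 | (2R)-2-[4-(tert-butyldimethylsilyloxy)-3-methoxyphenyl]-N-methoxy-N-methyl-2-(prop-2-yn-1-yloxy)acetamide | CON(C)C(=O)[C@H](OCC#C)c1ccc(O[Si](C)(C)C(C)(C)C)c(OC)c1 | intermediate
7 | (1R)-1-[4-(tert-butyldimethylsilyloxy)-3-methoxyphenyl]-3-(methoxymethoxy)-1-(prop-2-yn-1-yloxy)propan-2-one | COCOCC(=O)[C@H](OCC#C)c1ccc(O[Si](C)(C)C(C)(C)C)c(OC)c1 | intermediate
8 | (4-hydroxy-3-methoxyphenyl)boronic acid | COc1cc(B(O)O)ccc1O | starting material
9 | [4-(tert-butyldimethylsilyloxy)-3-methoxyphenyl]boronic acid | COc1cc(B(O)O)ccc1O[Si](C)(C)C(C)(C)C | intermediate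
10 | (2R,3S,4Z)-2-[4-(tert-butyldimethylsilyloxy)-3-methoxyphenyl]-4-{[4-(tert-butyldimethylsilyloxy)-3-methoxyphenyl]methylidene}-3-[(methoxymethoxy)methyl]tetrahydrofuran-3-ol | COCOC[C@]1(O)[C@@H](c2ccc(O[Si](C)(C)C(C)(C)C)c(OC)c2)OC/C1=C/c3ccc(O[Si](C)(C)C(C)(C)C)c(OC)c3 | intermediate
11 | (1S,3aS,4R,6aR)-1,4-bis[4-(tert-butyldimethylsilyloxy)-3-methoxyphenyl]tetrahydro-1H,3H-furo[3,4-c]furan-3a-ol | COc1cc([C@H]2OC[C@]3(O)[C@@H](c4ccc(O[Si](C)(C)C(C)(C)C)c(OC)c4)OC[C@H]23)ccc1O[Si](C)(C)C(C)(C)C | intermediate
12 | 8-hydroxypinoresinol, (1S,3aS,4R,6aR)-1,4-bis(4-hydroxy-3-methoxyphenyl)tetrahydro-1H,3H-furo[3,4-c]furan-3a-ol | COc1cc([C@H]2OC[C@]3(O)[C@@H](c4ccc(O)c(OC)c4)OC[C@H]23)ccc1O | target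

Total step count: 9 steps. Longest linear sequence: 8 steps (steps 1, 2, 3, 4, 5, 7, 8, 9); step 6 is a one-step side branch.

Steps most likely to fail

Step 7. The aryl–rhodium species may be diverted by rhodium acetylide formation at the terminal alkyne, the alkenyl–rhodium may lose the β-alkoxide to give an allene, or slow ring closure may allow enolisation at C4 and poor facial control at the ketone. The fallback forms the same aryl–C1 bond by cross-coupling after ring B is closed. It sets out from 7, which is cyclised with B2pin2 under CuCl/Xantphos/NaOt-Bu/MeOH (syn borylcupration with boron on C1, then addition of the alkenyl–copper to the ketone) to (2R,3S,Z)-2-[4-(tert-butyldimethylsilyloxy)-3-methoxyphenyl]-3-[(methoxymethoxy)methyl]-4-[(4,4,5,5-tetramethyl-1,3,2-dioxaborolan-2-yl)methylidene]tetrahydrofuran-3-ol F1. Suzuki–Miyaura coupling of F1 with (4-bromo-2-methoxyphenoxy)(tert-butyl)dimethylsilane F2 (from commercial 4-bromo-2-methoxyphenol and TBSCl) under PdCl2(dppf)/K3PO4 in dioxane/H2O should proceed with retention of alkene geometry and comes back to the route at 10.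

Step 8. Hydrogen-atom transfer may deliver H to the wrong face of C6a without the expected reversal, or the tertiary allylic alcohol may ionise and the ring aromatise to a furan. The fallback replaces the radical-polar closure by an ionic, stereospecific halocyclisation. It sets out from 10, which with N-iodosuccinimide/NaHCO3 in MeCN at 0 °C (iodonium on the face of the C3a hydroxyl, anti attack of the MOM ether oxygen at benzylic C1, loss of the MOM group) should give (1R,3aS,4R,6aS)-1,4-bis[4-(tert-butyldimethylsilyloxy)-3-methoxyphenyl]-6a-iodotetrahydro-1H,3H-furo[3,4-c]furan-3a-ol F3. Bu3SnH/AIBN in toluene at 80 °C then replaces iodine by hydrogen from the convex face of the bridgehead radical and comes back to the route at 11.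

Step 3. The carbene may add to the alkyne (cyclopropenation) or the proton shift may occur outside the ligand pocket and lower the enantiomeric purity. The fallback sets the carbinol first and alkylates afterwards. It sets out from 3, which is oxidised with dimethyldioxirane in acetone at 0 °C to methyl 2-[4-(tert-butyldimethylsilyloxy)-3-methoxyphenyl]-2-oxoacetate F4. Noyori transfer hydrogenation with RuCl(p-cymene)(TsDPEN) in the enantiomeric form that gives the (R)-alcohol, in HCO2H/Et3N, should give methyl (2R)-2-[4-(tert-butyldimethylsilyloxy)-3-methoxyphenyl]-2-hydroxyacetate F5. Ag2O and propargyl bromide in CH2Cl2 then alkylate the hydroxyl without added base and come back to the route at 5.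

Further compounds
F1 | step 7 | (2R,3S,Z)-2-[4-(tert-butyldimethylsilyloxy)-3-methoxyphenyl]-3-[(methoxymethoxy)methyl]-4-[(4,4,5,5-tetramethyl-1,3,2-dioxaborolan-2-yl)methylidene]tetrahydrofuran-3-ol | COCOC[C@]1(O)[C@@H](c2ccc(O[Si](C)(C)C(C)(C)C)c(OC)c2)OC/C1=C/B3OC(C)(C)C(C)(C)O3
F2 | step 7 | (4-bromo-2-methoxyphenoxy)(tert-butyl)dimethylsilane | COc1cc(Br)ccc1O[Si](C)(C)C(C)(C)C
F3 | step 8 | (1R,3aS,4R,6aS)-1,4-bis[4-(tert-butyldimethylsilyloxy)-3-methoxyphenyl]-6a-iodotetrahydro-1H,3H-furo[3,4-c]furan-3a-ol | COc1cc([C@H]2OC[C@]3(O)[C@@H](c4ccc(O[Si](C)(C)C(C)(C)C)c(OC)c4)OC[C@]23I)ccc1O[Si](C)(C)C(C)(C)C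
F4 | step 3 | methyl 2-[4-(tert-butyldimethylsilyloxy)-3-methoxyphenyl]-2-oxoacetate | COC(=O)C(=O)c1ccc(O[Si](C)(C)C(C)(C)C)c(OC)c1
F5 | step 3 | methyl (2R)-2-[4-(tert-butyldimethylsilyloxy)-3-methoxyphenyl]-2-hydroxyacetate | COC(=O)[C@H](O)c1ccc(O[Si](C)(C)C(C)(C)C)c(OC)c1
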